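The target is a linear tetramer of 2,4,6-trihydroxypropiophenone (rings A to D, three CH2 bridges) with four extra C-methyl groups. The route rests on cutting these four C–CH3 bonds at the quaternary C5 of terminal rings A and D. It exploits the fact that in the all-aromatic tetramer C5 of rings A and D, between the C4 and C6 oxygens, is the only ring carbon still bearing hydrogen; rings B and C are fully substituted. One treatment with iodomethane and methoxide should methylate each C5 twice and dearomatise both end rings. The precursor is built from the centre outwards through a double Mannich base.

Key step: step 5

Remark (numbering): in each ring C1 bears the propionyl group, C2, C4 and C6 bear oxygen, and C3 and C5 are the other two carbons; in rings A and D the bridge sits on C3.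
Remark (tautomers): the end rings of the target are enolised β-triketones, written as in the target string as 3,5-dihydroxy-6,6-dimethylcyclohexa-2,4-dien-1-ones with the ring carbonyl next to C(CH3)2; the 4,4-dimethylcyclohexa-2,5-dienone drawing is a tautomer of the same compound.
Remark (two-directional steps): intermediates are drawn with both chain ends at the same stage, although the ends should react independently; the target has no stereocentre, so no stereodescriptor is needed.

Step 1
Reactants: 1 phloroglucinol (anhydrous); 2 propionyl chloride
Product: 3 monomer 2,4,6-trihydroxypropiophenone
Conditions: 2 (1.05 equiv), AlCl3 (3.5 equiv), CH2Cl2–MeNO2, 0 °C to 40 °C; ice/1 M HCl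
Reagents that add atoms: propionyl chloride (2), CCC(=O)Cl
Why: Friedel–Crafts C-acylation of a very electron-rich arene, which should stop after one acyl group because the chelated aryl ketone–AlCl3 complex is strongly deactivated and only about one equivalent of 2 is offered.

Step 2
Reactants: 3 monomer 2,4,6-trihydroxypropiophenone (two molecules enter the product); 4 formaldehyde
Product: 6 central dimer bis(3-propionyl-2,4,6-trihydroxyphenyl)methane, via hydroxymethyl monomer 5 (not isolated)
Conditions: 3 (6 equiv), 37% aq. CH2O (1 equiv, slow addition), cat. HCl, EtOH–H2O, rt; filter, recover excess 3
Reagents that add atoms: formaldehyde (4), C=O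
Why: Acid-catalysed hydroxyalkylation followed by Friedel–Crafts-type benzylation (the novolac regime of phenol–formaldehyde chemistry), in which 4 hydroxymethylates one C–H of 3 to give 5, 5 ionises and is trapped by the large excess of 3, and the poorly soluble 6 should leave the solution before its own free C–H positions can react.

Step 3
Reactants: 6 central dimer; 4 formaldehyde; 7 dimethylamine
Product: 8 double Mannich base bis[3-(dimethylaminomethyl)-5-propionyl-2,4,6-trihydroxyphenyl]methane
Conditions: 40% aq. Me2NH (2.6 equiv) premixed with 37% aq. CH2O (2.3 equiv), EtOH, 0 °C to rt
Reagents that add atoms: formaldehyde (4), C=O; dimethylamine (7), CNC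
Why: Twofold Mannich reaction at the single free C–H of each ring of 6, which has a defined end point because no other ring position is open, and in which the formaldehyde is bound beforehand to an excess of secondary amine so that it cannot forge further CH2 bridges.

Step 4
Reactants: 8 double Mannich base; 3 monomer 2,4,6-trihydroxypropiophenone (two molecules enter the product)
Product: 10 all-aromatic linear tetramer (rings A to D), via bis(ortho-quinone methide) 9 (not isolated)
Conditions: 3 (12 equiv), AcOH (4 equiv), 1,4-dioxane, 70 °C, Ar; excess 3 washed out with hot water
Reagents that add atoms: monomer 2,4,6-trihydroxypropiophenone (3), CCC(=O)c1c(O)cc(O)cc1O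
Why: Thermal loss of dimethylamine from an ortho-hydroxybenzylamine gives the ortho-quinone methide stage 9, and Michael-type addition of a ring C–H carbon of 3 followed by rearomatisation forms each outer bridge, while the large excess of 3 outcompetes the new end rings as nucleophiles and the acetic acid keeps the medium non-basic so that the central bridge should not exchange.

Step 5
Reactants: 10 all-aromatic linear tetramer; 11 iodomethane
Product: 13 target CNP0541376.0, via terminal bis(C-methyl) tetramer 12 (not isolated)
Conditions: NaOMe (6 equiv at the start, 4 equiv fed in parallel with MeI), MeI (4.1 equiv, slow addition), degassed MeOH, 0 °C to 15 °C, Ar; cold 1 M HCl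
Reagents that add atoms: iodomethane (11), CI
Why: Methoxide turns 10 into a polyphenoxide in which C5 of rings A and D attacks iodomethane in an SN2 step, proton loss restores the arene (stage 12), and a second SN2 attack from the same carbon creates C(CH3)2 and leaves each end ring as the anion of an enolised β-triketone. The closest known reaction type is the alkylative dearomatisation of acylphloroglucinols with MeI and NaOMe to acylfilicinic acids, and the 3-alkyl-5,5-dialkyl pattern sought here is the one at which base-mediated polyalkylation of acylphloroglucinols to hop β-acid-type products comes to rest. No ring is closed and no stereocentre arises, since each new quaternary carbon carries two identical methyl groups. The step needs C- over O-methylation, which the hydrogen-bonding solvent and the soft electrophile favour, and attack at C5 of rings A and D rather than ipso attack at a bridge- or acyl-bearing carbon, which rests on C5 being the only unsubstituted ring carbon whereas every ipso attack would build a quaternary centre next to a bulky, fully substituted arylmethyl group. It must also stop at two methyl groups per end, which should follow from the low nucleophilicity of the strongly acidic filicinic-type anion, whose only remaining nucleophilic carbon C3 is blocked by the bridge, and from the limit of four equivalents of MeI. Metering the base so that little free methoxide is present, low temperature, short contact time and exclusion of air are meant to hold back base-induced exchange of the CH2 bridges, loss of MeI to the solvent and oxidation of the polyphenoxide.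

Compound list
1 | phloroglucinol (benzene-1,3,5-triol) | Oc1cc(O)cc(O)c1 | starting material
2 | propionyl chloride | CCC(=O)Cl | starting material
3 | monomer, 2,4,6-trihydroxypropiophenone (1-(2,4,6-trihydroxyphenyl)propan-1-one) | CCC(=O)c1c(O)cc(O)cc1O | intermediate
4 | formaldehyde (37% aqueous solution) | C=O | starting material
5 | hydroxymethyl monomer, 3-(hydroxymethyl)-2,4,6-trihydroxypropiophenone (formed in the flask) | CCC(=O)c1c(O)cc(O)c(CO)c1O | intermediate
6 | central dimer, bis(3-propionyl-2,4,6-trihydroxyphenyl)methane; one free C–H per ring | CCC(=O)c1c(O)cc(O)c(Cc2c(O)cc(O)c(C(=O)CC)c2O)c1O | intermediate
7 | dimethylamine (40% aqueous solution) | CNC | starting material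
8 | double Mannich base, bis[3-(dimethylaminomethyl)-5-propionyl-2,4,6-trihydroxyphenyl]methane | CCC(=O)c1c(O)c(CN(C)C)c(O)c(Cc2c(O)c(CN(C)C)c(O)c(C(=O)CC)c2O)c1O | intermediate
9 | bis(ortho-quinone methide): dimer 8 after loss of both amines, each ring a 6-methylidenecyclohexa-2,4-dienone carrying exocyclic C=CH2 next to a ring C=O (formed in the flask) | C=C1C(=O)C(CC2=C(O)C(C(=O)CC)=C(O)C(=C)C2=O)=C(O)C(C(=O)CC)=C1O | intermediate
10 | all-aromatic linear tetramer: four 2,4,6-trihydroxypropiophenone rings A–B–C–D joined by three CH2 bridges; rings B and C fully substituted, rings A and D each keep C5–H | CCC(=O)c1c(O)cc(O)c(Cc2c(O)c(Cc3c(O)c(Cc4c(O)cc(O)c(C(=O)CC)c4O)c(O)c(C(=O)CC)c3O)c(O)c(C(=O)CC)c2O)c1O | intermediate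
11 | iodomethane | CI | starting material
12 | terminal bis(C-methyl) tetramer: 10 with one CH3 on C5 of ring A and of ring D, all rings still aromatic (formed in the flask) | CCC(=O)c1c(O)c(C)c(O)c(Cc2c(O)c(Cc3c(O)c(Cc4c(O)c(C)c(O)c(C(=O)CC)c4O)c(O)c(C(=O)CC)c3O)c(O)c(C(=O)CC)c2O)c1O | intermediate
13 | CNP0541376.0: rings B and C as in 10, rings A and D as 3,5-dihydroxy-6,6-dimethyl-2-propionylcyclohexa-2,4-dien-1-ones bridged through C4 of that name | CCC(=O)C1=C(O)C(Cc2c(O)c(Cc3c(O)c(CC4=C(O)C(C)(C)C(=O)C(C(=O)CC)=C4O)c(O)c(C(=O)CC)c3O)c(O)c(C(=O)CC)c2O)=C(O)C(C)(C)C1=O | target

Total step count: 5
Longest linear sequence: 5 steps (1 → 3 → 6 → 8 → 10 → 13)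

Steps most likely to fail

Risk 1 (step 5, key step). Alkyl-bearing carbons of phloroglucinol anions are intrinsically good nucleophiles. Ipso methylation at bridge-bearing carbons (C3 of rings A and D, C3 and C5 of rings B and C) may therefore compete with attack at C5. O-methylation, uneven methylation of the two ends and retro-Michael exchange of the bridges in the basic medium may add to a mixture that is hard to separate at this molecular size. The fallback moves the methylation to the monomer stage and forms the outer bridges last.
- It sets out from 3, which undergoes the known alkylative dearomatisation with NaOMe and 11 in MeOH.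
- This passes through 3-methyl-2,4,6-trihydroxypropiophenone F1 and gives propionylfilicinic acid F2, which is freed from under- and over-methylated material while the molecules are still small.
- An excess of F2 is then heated with the double Mannich base 8 under the conditions of step 4, so that the quinone methide stage 9 is captured by the single ring C–H of F2. This nucleophile cannot extend the chain.
- The fallback comes back to the route at the target 13.

Risk 2 (step 4). Every captured monomer keeps a free C5–H, so the chain may grow beyond the tetramer. The large excess of 3 may also exchange into the central bridge and cut the chain back to dimers, and the quinone methide may react with itself. The fallback changes the bond set from 1 + 2 + 1 to 2 + 2.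
- It sets out from 6, used in large excess and recovered afterwards.
- Slow addition of 4 under the acid catalysis of step 2 in aqueous dioxane should form the mono(hydroxymethyl) dimer F3. This ionises and is trapped by the free C–H of a second molecule of 6.
- The new bridge then becomes the central one, and the fallback comes back to the route at 10 without amine, base or monomer in the flask.
- The possible by-products differ from 10 by whole dimer units, which should ease separation.

Risk 3 (step 2). Both 3 and 6 carry free ring positions, so condensation may run on to trimers and higher oligomers. The fallback uses the aminomethyl group first as a blocking group and later as the leaving group.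
- It sets out from 3, which reacts with one equivalent of premixed 4 and 7 at 0 °C to give the mono-Mannich base 3-(dimethylaminomethyl)-2,4,6-trihydroxypropiophenone F4.
- F4 is separated from doubly aminomethylated material by pH-controlled extraction or crystallisation.
- F4 has only one free ring C–H. Its hydrochloride is condensed with half an equivalent of 4 under acid catalysis through the 5-hydroxymethyl derivative F5, and this can only end at the dimer stage.
- The fallback comes back to the route at 8.

Further compounds
F1 | step 5 | 3-methyl-2,4,6-trihydroxypropiophenone (formed in the flask) | CCC(=O)c1c(O)cc(O)c(C)c1O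
F2 | step 5 | propionylfilicinic acid, 3,5-dihydroxy-6,6-dimethyl-2-propionylcyclohexa-2,4-dien-1-one | CCC(=O)C1=C(O)C=C(O)C(C)(C)C1=O
F3 | step 4 | mono(hydroxymethyl) dimer, 6 with CH2OH on the free carbon of one ring (formed in the flask) | CCC(=O)c1c(O)cc(O)c(Cc2c(O)c(CO)c(O)c(C(=O)CC)c2O)c1O
F4 | step 2 | mono-Mannich base, 3-(dimethylaminomethyl)-2,4,6-trihydroxypropiophenone | CCC(=O)c1c(O)cc(O)c(CN(C)C)c1O
F5 | step 2 | 3-(dimethylaminomethyl)-5-(hydroxymethyl)-2,4,6-trihydroxypropiophenone (formed in the flask) | CCC(=O)c1c(O)c(CO)c(O)c(CN(C)C)c1O
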